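(The numbers in the tables come from a simulation with constants of no real substance; noise was put on by code.)

Late in the red flask, starting material and coupling partner have both fallen far, so the late rate can show which of them the rate follows.

| setting | red | green | grey |
|---|---|---|---|
| starting material | 0.400 M | 0.200 M | 0.400 M |
| coupling partner | 0.400 M | 0.400 M | 0.400 M |
| free catalyst | 0.00800 M | 0.00800 M | 0.00320 M |
| time |  |  | 18 min |

- red run (time / min: [target] / M): 0.72: 0.020; 1.1: 0.020; 1.8: 0.047; 2.9: 0.065; 4.5: 0.097; 7.2: 0.139; 11: 0.197; 18: 0.283
- green run (time / min: [target] / M): 0.72: 0.010; 1.1: 0.018; 1.8: 0.023; 2.9: 0.036; 4.5: 0.058; 7.2: 0.085; 11: 0.110; 18: 0.152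

(readings scatter by 0.004 M)

- Overall: starting material + coupling partner -> target, with free catalyst as catalyst.
- Constant volume, constant temperature.
- What is held in complexes is read along with the free species.
- "The second partner" is coupling partner.
- An order is taken over about fifteen percent of the charge, up and down.

- how the opening rate goes with [starting material] round the charge of the red run: the exponent of the rate at two percent of starting material gone to target (one fixed amount of target, the same in the runs compared)
- target in the grey run at 18 min, as a share of the starting material charged

Between 11 min and 18 min the red flask makes target at 0.0123 M min⁻¹, with about 0.160 M left of each reactant. The green flask, over its first 4.5 min, makes target at 0.0129 M min⁻¹ on average, with about 0.171 M of starting material and 0.371 M of coupling partner. The ratio of these two read rates, red late over green early, is 0.953, that of c(starting material) 0.936, and that of c(coupling partner) 0.431, so the rate, as read, follows starting material and shows little of the partner.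

How strongly does it follow? The red flask reads 0.065 M at 2.9 min, nearly the amount that the green flask reads at 4.5 min, so the red average rate up to that point is 0.0224 M min⁻¹. Between these two charges, the two average rates read as an order of 0.798.

The grey flask has red's charges of both reactants, so what remains is catalyst, which neither run varied. My reckoning assumes that rate goes with catalyst, so flasks of equal reactant charges share one curve against the catalyst clock, c(free catalyst) multiplied by time. Grey's clock at 18 min is 3.46 M·s, which red reaches at 7.20 min, where red read 0.139 M, or 34.8% of the charge.

The forecast gives 0.72, where my reading is 0.798, and 35%, with the words “I assume rate is proportional to catalyst, which is untested”.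

The flask gives 0.66 and 11.0%.

    free catalyst + starting material → loaded catalyst + by-product (20.70 L mol⁻¹ min⁻¹)
    loaded catalyst + coupling partner → target + free catalyst (122.4 L mol⁻¹ min⁻¹)
    free catalyst + impurity → spent catalyst
    2 starting material ⇌ idle substrate dimer, settled at all times (1.510 L mol⁻¹)

The impurity, a catalyst poison in the usual term, turns 0.00262 M of free catalyst into spent catalyst at once, holding the grey flask at 11.0% against 49.8% without it. The clock should therefore count working catalyst: 0.00538 M in red and 5.80 × 10⁻⁴ M in grey. Grey's 18 min then equals 1.94 min of red, close to the red reading of 0.047 M at 1.8 min. Without the impurity, grey's unreduced clock equals 10.7 min of red, and the red flask comes to half of its charge at 10.8 min.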